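Abbreviations used in names: TBS = tert-butyldimethylsilyl, PMB = 4-methoxybenzyl, Bcy = (1S,4R,5R,6S)-4-[3-(TBSO)pent-1-en-2-yl]-1,3,6-trimethylbicyclo[3.1.0]hex-2-en-6-yl.

## Analysis of the target

The target 32 is a bicyclo[3.1.0]hex-2-ene. The core is numbered C1 (methylated ring fusion), C2=C3 (methyl on C3), C4 (ring CH carrying the 3-oxopent-1-en-2-yl group), C5 (ring-fusion CH) and C6 (cyclopropane apex carrying a methyl and the 2-methoxy-3,5-dimethyl-4-oxo-4H-pyran-6-yl group). It has four contiguous stereocentres, (1S,4R,5R,6S). C1 and C5 are cis by ring constraint, the C6 methyl is endo (over the five-membered ring) with the pyrone exo, and the C4 side chain sits on the ring face opposite the cyclopropane. C1 and C6 are vicinal quaternary carbons with no heteroatom to anchor an asymmetric reaction. The sensitive groups are: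
- the α-methylene ketone, a Michael acceptor whose isomerisation into conjugation would destroy C4;
- the doubly allylic, cyclopropylcarbinyl C4–H;
- the vinylcyclopropane, which opens under acid or radical conditions;
- the α-methoxy-γ-pyrone, whose O-methylation regiochemistry has to be controlled.

The difficulty is to set three carbon stereocentres on one cyclopropane in absolute terms, to place C4 next to them, and to attach a fully substituted pyrone to quaternary C6. The strategy rests on two features. C5 is the only ring-fusion carbon with a hydrogen and is bonded to both C1 and C6, which is the pattern left by a terminal alkyne carbon that has added across a C1=C6 alkene. The C2=C3–C4 allyl unit can come by allylic transposition from an oxygen at C2, and that carbinol carbon can be the single stereocentre from which all others are relayed.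

## Retrosynthetic reasoning

**Enone last.** The α-methylene ketone of 32 is the most fragile group, so it is unveiled in the final step by oxidation of the allylic alcohol 31, which comes from silyl ether 30. Only the C–O oxidation level changes; the side-chain carbinol is a temporary centre.

**Pyrone.** The pyrone cannot be joined to quaternary C6 by a coupling, so its ring is cut at the O1–C2 bond and at the bond between the carbinol-derived carbon and the chain. Methoxypyrone 30 goes back to hydroxypyrone 29, diketo ester 28, aldol adduct 27, and finally aldehyde 24 plus the dianion 26 of keto ester 25. The forward sequence has to add a five-carbon propionate chain to a neopentyl-type aldehyde and then close and methylate the ring with the right regiochemistry.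

**C6 carbon.** Aldehyde 24 comes from alcohol 23 and PMB ether 22. Carrying the C6 substituent as an ether keeps the alkene of the key-step substrate electron-rich.

**C4 side chain.** The C4–side-chain bond of 22 is cut with allylic transposition, which gives carbamate 14 and the vinylmagnesium reagent 20 (from bromide 18, made from pentynol 15 through 16). Cutting here moves the oxygen to C2, where it can serve as stereocontrol element for the core. The forward reaction must deliver the vinyl group to C4 on the face of the departing oxygen. A carbamate-directed, copper-mediated syn-SN2' substitution does this, and that face is also the one away from the cyclopropane.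

**Core (key disconnection).** Carbamate 14 comes from alcohol 13 and silyl ether 12. In 12 the bonds C1–C5 and C5–C6 are cut together, which opens both rings and leads to the acyclic 1,5-enyne 11. This removes three stereocentres and two rings in one step and leaves a precursor with a single controlling carbinol. The forward reaction is a gold-catalysed enyne cycloisomerisation. It must transfer the (E)-alkene geometry to C6 and must choose the alkene face from the C2 carbinol.

**Enyne.** Enyne 11 is the silyl ether of anti-alcohol 10. The bond between the propargylic carbon and the carbinol carbon is cut, which gives enal 6 and the allenylzinc reagent 9 from mesylate 8 of butynol 7. The palladium-mediated zincation and addition proceed with net inversion at the propargylic carbon, so the (S)-alcohol 7 is required for (3R); the anti preference then gives (4R). Only C4 of 10 survives the key step as a stereocentre, so the diastereomeric purity of 10 becomes the enantiomeric purity of 12.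

**Enal.** Enal 6 goes back through 5 and diol 4 to dibromide 2 and diene 1. The 1,4-addition to the diene installs the tetrasubstituted (E)-alkene with both termini functionalised in one step.

## Alternatives that were turned down

**Alternative 1:** The cyclopropane is disconnected at C5–C6 by a ring contraction. A [2+2] cycloaddition of 1,3-dimethylcyclopenta-1,3-diene A1 with chloro(methyl)ketene A2 would give the chlorocyclobutanone A3. In the key step, methoxide adds to the carbonyl of A3 and the C5–acyl bond shifts to the chlorine-bearing carbon with loss of chloride (quasi-Favorskii), which gives the cyclopropane ester A4.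
- For: it reaches the whole carbon core with all three methyls in two steps from simple materials, and the ester of A4 is already at the right oxidation level for the pyrone. On step count to the core it is clearly stronger than the chosen route.
- Against: A1 is a mixture of equilibrating double-bond isomers, and the ketene must pick the right alkene and orientation while creating two vicinal quaternary carbons. The C6 configuration depends on which C7 epimer of A3 contracts, and the cycloaddition gives both. Everything is racemic. A4 has an unfunctionalised CH2 at C4, so the side chain would need an allylic functionalisation with facial control and no directing group.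
- Comparison: the chosen route is longer but supplies absolute configuration from a carbinol and a built-in oxygen handle that sets C4.

**Alternative 2:** The cyclopentene is disconnected at C3–C4 by contraction of a cyclopropane-fused cyclohexenone. In the key step the diazo ketone A5 is irradiated, loses dinitrogen, and the alkenyl carbon C3 migrates to the carbene carbon (Wolff rearrangement). The ketene is trapped as the N-methoxy-N-methylamide A6.
- For: the C4 carbon substituent arrives directly at the carboxyl level without an organometallic coupling on a strained allylic system. On that point it is stronger than the chosen route.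
- Against: C4 is set by protonation of a ketene-derived enol and is therefore under weak control; correction by epimerisation risks moving the C2=C3 alkene. The amide carbon must still become a 1,1-disubstituted alkene carbon bearing a propanoyl group, which costs several steps. A5 already contains C1, C5 and C6 with the two quaternary carbons, so the hard stereochemical problem is postponed, not solved. The enone chromophore of A5 invites competing photochemistry.
- Comparison: the chosen route builds the cyclopropane stereocentres in the same step that makes the rings.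

**Alternative 3:** The bonds C1–C2 and C5–C6 are disconnected by a type A photorearrangement. The arene methyl 4-methoxy-2,5-dimethylbenzoate A7 would be dearomatised by reductive methylation and adjusted to the cross-conjugated dienone A8. In the key step, irradiation near 366 nm bonds the two β-carbons and the quaternary carbon then pivots to an α-carbon, which gives the bicyclic enone ester A9.
- For: all methyls and the ester come from a cheap aromatic compound, the shift is stereospecific at the migrating carbon, and the C4 carbonyl is a handle. On the cost of the starting material it is as strong as or stronger than the chosen route.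
- Against: A8 is unsymmetrical, so the quaternary carbon can pivot towards either α-carbon and a regioisomer is expected. A8 is chiral and would need an asymmetric dearomatisation. A9 can react further photochemically. Turning the C4 carbonyl into a C4–H bearing the side chain with the right configuration means deoxygenating a tertiary, doubly allylic, cyclopropylcarbinyl alcohol, where cationic or radical intermediates threaten the cyclopropane.
- Comparison: the chosen route sets C4 by a stereospecific substitution and needs no photochemistry.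

Key step: step 8

Assumption: pent-1-yn-3-ol 15 is used as the racemate, so every intermediate that carries the side-chain carbinol carbon (16–20, 22–24, 27–31) is a mixture of both configurations at that carbon; the last step converts it to a carbonyl.

## Route

Step 1
Reactants: 1 2,3-dimethylbuta-1,3-diene
Product: 2 (E)-1,4-dibromo-2,3-dimethylbut-2-ene
Conditions: Br2 (1.0 equiv), CH2Cl2, −20 °C → 0 °C; recrystallisation from hexane
Reagents that add atoms: bromine BrBr
Why: Electrophilic 1,4-addition of bromine to a conjugated diene; the 1,4-adduct with the tetrasubstituted alkene is the thermodynamic product and the (E)-isomer should crystallise.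

Step 2
Reactants: 2 (E)-1,4-dibromo-2,3-dimethylbut-2-ene
Product: 4 (E)-2,3-dimethylbut-2-ene-1,4-diol, via diacetate 3 (not isolated)
Conditions: KOAc (2.5 equiv), DMF, 60 °C; then K2CO3 (cat.), MeOH, rt
Reagents that add atoms: potassium acetate CC(=O)[O-].[K+]
Why: Double SN2 displacement of primary allylic bromides by acetate, then transesterification; SN2' attack would have to occur at a fully substituted carbon, so the alkene geometry is kept.

Step 3
Reactants: 4 (E)-2,3-dimethylbut-2-ene-1,4-diol
Product: 5 (E)-2,3-dimethyl-4-(PMBO)but-2-en-1-ol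
Conditions: NaH (1.0 equiv), PMBCl (1.0 equiv), Bu4NI (cat.), THF/DMF, 0 °C → rt; 4 in threefold excess and recovered
Reagents that add atoms: 4-methoxybenzyl chloride COc1ccc(CCl)cc1
Why: Williamson etherification; monoprotection of the symmetrical diol is statistical and is biased by the excess of diol.

Step 4
Reactants: 5 (E)-2,3-dimethyl-4-(PMBO)but-2-en-1-ol
Product: 6 (E)-2,3-dimethyl-4-(PMBO)but-2-enal
Conditions: MnO2 (10 equiv), CH2Cl2, rt
Reagents that add atoms: none
Why: Chemoselective oxidation of a primary allylic alcohol by activated MnO2 under neutral conditions, which should leave the ether and the (E)-geometry untouched.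

Step 5
Reactants: 7 (S)-but-3-yn-2-ol
Product: 8 (S)-but-3-yn-2-yl methanesulfonate
Conditions: MsCl, Et3N, CH2Cl2, −78 °C → 0 °C
Reagents that add atoms: methanesulfonyl chloride CS(=O)(=O)Cl
Why: Sulfonylation at oxygen; no bond to the stereocentre is broken, so the configuration is retained.

Step 6
Reactants: 6 (E)-2,3-dimethyl-4-(PMBO)but-2-enal; 8 (S)-but-3-yn-2-yl methanesulfonate
Product: 10 (3R,4R,5E)-3,5,6-trimethyl-7-(PMBO)hept-5-en-1-yn-4-ol, via allenylzinc reagent 9 (not isolated)
Conditions: Pd(OAc)2 (5 mol%), PPh3 (5 mol%), Et2Zn (3 equiv), THF, −78 °C → −20 °C; NH4Cl (aq); chromatographic removal of the minor syn isomer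
Reagents that add atoms: none
Why: Marshall propargylation: zerovalent palladium displaces the mesylate in an anti SN2' sense, transmetallation to zinc is retentive and 9 adds through a cyclic SE2' transition state, so the propargylic carbon forms with net inversion and the (S)-mesylate gives (3R). The aldehyde substituent avoids the allenyl methyl in that transition state, which gives the anti adduct and therefore (4R). The syn isomer carries (4S) and must be removed, because C4 alone decides the absolute configuration after step 8.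

Step 7
Reactants: 10 (3R,4R,5E)-3,5,6-trimethyl-7-(PMBO)hept-5-en-1-yn-4-ol
Product: 11 (3R,4R,5E)-4-(TBSO)-3,5,6-trimethyl-7-(PMBO)hept-5-en-1-yne
Conditions: TBSOTf, 2,6-lutidine, CH2Cl2, −78 °C → 0 °C
Reagents that add atoms: tert-butyldimethylsilyl trifluoromethanesulfonate CC(C)(C)[Si](C)(C)OS(=O)(=O)C(F)(F)F
Why: Silylation of a hindered secondary alcohol with the silyl triflate; the ether blocks attack of the hydroxyl on the gold-activated alkyne and enlarges the group that steers the next step.

Step 8
Reactants: 11 (3R,4R,5E)-4-(TBSO)-3,5,6-trimethyl-7-(PMBO)hept-5-en-1-yne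
Product: 12 (1S,2R,5S,6S)-2-(TBSO)-6-(PMBOCH2)-1,3,6-trimethylbicyclo[3.1.0]hex-3-ene
Conditions: (Ph3P)AuCl (3 mol%), AgSbF6 (3 mol%), premixed and filtered from AgCl, CH2Cl2, 0 °C → rt; Et3N quench
Reagents that add atoms: none
Why: Cationic (Ph3P)Au+ binds the terminal alkyne of 11; alkene carbon C1 attacks the terminal alkyne carbon (the future C5) and the tertiary cation developing at C6 is captured by the same carbon, which gives a cyclopropyl gold carbene with the metal on C4. A 1,2-hydride shift from C3 to C4 and loss of gold then give the C3=C4 alkene of 12 and erase the C3 stereocentre. The closest known reaction type is the gold-catalysed cycloisomerisation of 1,5-enynes to bicyclo[3.1.0]hex-2-enes. The cyclopentene closes in a 5-endo-dig mode and the cyclopropane in a 3-exo mode onto the gold-bearing vinyl carbon. C1 and C5 are set together, cis by ring constraint, and their sense is controlled by the C2 silyloxy stereocentre: allylic 1,3-strain with the methyl on C6 keeps C2–H in the alkene plane, so the alkyne arm reaches the alkene face opposite the silyloxy group. C6 is set by stereospecific suprafacial addition across the (E)-alkene, which puts its methyl endo and the ether-bearing carbon exo. The step needs endo cyclisation with hydride-shift termination in preference to six-membered-ring skeletal rearrangement, and the ionisable allylic cyclopropylcarbinyl silyl ether of the product must survive; the propargylic hydrogen at C3, low catalyst loading, low temperature and the amine quench should secure this. The anti relationship in 11 also keeps the C3 methyl on the face away from the endo methyl of C6 during ring closure.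

Step 9
Reactants: 12 (1S,2R,5S,6S)-2-(TBSO)-6-(PMBOCH2)-1,3,6-trimethylbicyclo[3.1.0]hex-3-ene
Product: 13 (1S,2R,5S,6S)-6-(PMBOCH2)-1,3,6-trimethylbicyclo[3.1.0]hex-3-en-2-ol
Conditions: TBAF, THF, 0 °C → rt
Reagents that add atoms: none
Why: Fluoride-mediated desilylation under basic conditions, which avoids ionisation of the allylic cyclopropylcarbinyl C–O bond.

Step 10
Reactants: 13 (1S,2R,5S,6S)-6-(PMBOCH2)-1,3,6-trimethylbicyclo[3.1.0]hex-3-en-2-ol
Product: 14 (1S,2R,5S,6S)-6-(PMBOCH2)-1,3,6-trimethylbicyclo[3.1.0]hex-3-en-2-yl N-phenylcarbamate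
Conditions: PhNCO, Et3N (cat.), CH2Cl2, rt; used without acidic chromatography
Reagents that add atoms: phenyl isocyanate O=C=Nc1ccccc1
Why: Addition of the alcohol to the isocyanate gives the carbamate under neutral conditions with retention at C2.

Step 11
Reactants: 15 pent-1-yn-3-ol
Product: 16 3-(TBSO)pent-1-yne
Conditions: TBSCl, imidazole, DMF, rt
Reagents that add atoms: tert-butyldimethylsilyl chloride CC(C)(C)[Si](C)(C)Cl
Why: Standard silylation of a secondary propargylic alcohol.

Step 12
Reactants: 16 3-(TBSO)pent-1-yne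
Product: 18 2-bromo-3-(TBSO)pent-1-ene, via bromoalkenylborane 17 (not isolated)
Conditions: B-bromo-9-BBN, CH2Cl2, 0 °C; then AcOH, 0 °C → rt
Reagents that add atoms: B-bromo-9-borabicyclo[3.3.1]nonane BrB1C2CCCC1CCC2
Why: Syn bromoboration of the terminal alkyne places bromine on the internal carbon, and protodeboronation with acetic acid gives the 2-bromo-1-alkene; haloboration should be faster than Lewis-acid cleavage of the hindered silyl ether at 0 °C.

Step 13
Reactants: 14 (1S,2R,5S,6S)-6-(PMBOCH2)-1,3,6-trimethylbicyclo[3.1.0]hex-3-en-2-yl N-phenylcarbamate; 18 2-bromo-3-(TBSO)pent-1-ene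
Product: 22 (1S,4R,5R,6S)-4-[3-(TBSO)pent-1-en-2-yl]-6-(PMBOCH2)-1,3,6-trimethylbicyclo[3.1.0]hex-2-ene, via vinyllithium 19 (not isolated), via vinylmagnesium bromide 20 (not isolated), via lithium carbamate 21 (not isolated)
Conditions: 18: t-BuLi (2.0 equiv), Et2O, −78 °C, then MgBr2·OEt2, −78 °C → 0 °C; 14: MeLi (1.0 equiv), THF, −78 °C, then CuI (1.0 equiv), −78 °C → 0 °C; combine, 0 °C → rt; NH4Cl (aq)
Reagents that add atoms: none
Why: Carbamate-directed syn-SN2' allylic substitution: the N-lithiated carbamate binds monovalent copper, and the amido(vinyl)cuprate delivers the vinyl group within the complex to C4 on the face of the departing oxygen. That face is also the one away from the cyclopropane and its endo methyl, so C4 is set with the side chain anti to the cyclopropane (4R) and the alkene moves to C2=C3.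

Step 14
Reactants: 22 (1S,4R,5R,6S)-4-[3-(TBSO)pent-1-en-2-yl]-6-(PMBOCH2)-1,3,6-trimethylbicyclo[3.1.0]hex-2-ene
Product: 23 [(1S,4R,5R,6S)-4-[3-(TBSO)pent-1-en-2-yl]-1,3,6-trimethylbicyclo[3.1.0]hex-2-en-6-yl]methanol
Conditions: DDQ (1.2 equiv), CH2Cl2/pH 7 buffer (10:1), 0 °C
Reagents that add atoms: none
Why: Oxidative cleavage of the electron-rich benzylic ether through its charge-transfer complex with the quinone; at 0 °C in buffered medium this should be faster than hydride abstraction from the doubly allylic C4–H, and the silyl ether is inert.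

Step 15
Reactants: 23 [(1S,4R,5R,6S)-4-[3-(TBSO)pent-1-en-2-yl]-1,3,6-trimethylbicyclo[3.1.0]hex-2-en-6-yl]methanol
Product: 24 (1S,4R,5R,6S)-4-[3-(TBSO)pent-1-en-2-yl]-1,3,6-trimethylbicyclo[3.1.0]hex-2-ene-6-carbaldehyde
Conditions: Dess–Martin periodinane, NaHCO3, CH2Cl2, 0 °C → rt
Reagents that add atoms: none
Why: Dess–Martin oxidation of a primary alcohol; the aldehyde has a quaternary α-carbon and cannot epimerise.

Step 16
Reactants: 24 (1S,4R,5R,6S)-4-[3-(TBSO)pent-1-en-2-yl]-1,3,6-trimethylbicyclo[3.1.0]hex-2-ene-6-carbaldehyde; 25 methyl 2-methyl-3-oxopentanoate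
Product: 27 methyl 5-hydroxy-2,4-dimethyl-3-oxo-5-(Bcy)pentanoate, via dianion 26 (not isolated)
Conditions: 25: NaH, THF, 0 °C, then n-BuLi, 0 °C; then 24, −78 °C → −20 °C; NH4Cl (aq)
Reagents that add atoms: none
Why: Aldol addition of a β-keto ester dianion, which reacts at its more basic γ-carbon; the new stereocentres are mixtures and are removed in steps 17 and 18.

Step 17
Reactants: 27 methyl 5-hydroxy-2,4-dimethyl-3-oxo-5-(Bcy)pentanoate
Product: 28 methyl 2,4-dimethyl-3,5-dioxo-5-(Bcy)pentanoate
Conditions: Dess–Martin periodinane, NaHCO3, CH2Cl2, rt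
Reagents that add atoms: none
Why: Dess–Martin oxidation of the secondary alcohol to the β,δ-diketo ester under buffered conditions that avoid retro-aldol cleavage.

Step 18
Reactants: 28 methyl 2,4-dimethyl-3,5-dioxo-5-(Bcy)pentanoate
Product: 29 4-hydroxy-3,5-dimethyl-6-(Bcy)-2H-pyran-2-one
Conditions: DBU, toluene, 60 °C; NaH2PO4 (aq) work-up
Reagents that add atoms: none
Why: Base-mediated lactonisation: the enol oxygen of the δ-ketone attacks the ester and methanol is lost, which gives the aromatic 4-hydroxy-2-pyrone.

Step 19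
Reactants: 29 4-hydroxy-3,5-dimethyl-6-(Bcy)-2H-pyran-2-one
Product: 30 2-methoxy-3,5-dimethyl-6-(Bcy)-4H-pyran-4-one
Conditions: MeOTf (1.5 equiv), CH2Cl2, 0 °C → rt; then NaHCO3 (aq)
Reagents that add atoms: methyl trifluoromethanesulfonate COS(=O)(=O)C(F)(F)F
Why: Regioselective O-methylation of a neutral 4-hydroxy-2-pyrone by a hard methylating agent; the lactone carbonyl oxygen is the most nucleophilic site, and deprotonation of the resulting hydroxypyrylium gives the α-methoxy-γ-pyrone.

Step 20
Reactants: 30 2-methoxy-3,5-dimethyl-6-(Bcy)-4H-pyran-4-one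
Product: 31 6-[(1S,4R,5R,6S)-4-(3-hydroxypent-1-en-2-yl)-1,3,6-trimethylbicyclo[3.1.0]hex-2-en-6-yl]-2-methoxy-3,5-dimethyl-4H-pyran-4-one
Conditions: TBAF, AcOH (1:1), THF, rt
Reagents that add atoms: none
Why: Buffered fluoride desilylation of the secondary allylic silyl ether; the methoxypyrone should tolerate these near-neutral conditions.

Step 21
Reactants: 31 6-[(1S,4R,5R,6S)-4-(3-hydroxypent-1-en-2-yl)-1,3,6-trimethylbicyclo[3.1.0]hex-2-en-6-yl]-2-methoxy-3,5-dimethyl-4H-pyran-4-one
Product: 32 2-methoxy-3,5-dimethyl-6-[(1S,4R,5R,6S)-1,3,6-trimethyl-4-(3-oxopent-1-en-2-yl)bicyclo[3.1.0]hex-2-en-6-yl]-4H-pyran-4-one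
Conditions: Dess–Martin periodinane, NaHCO3, CH2Cl2, 0 °C; chromatography on neutral silica
Reagents that add atoms: none
Why: Dess–Martin oxidation of the allylic alcohol to the α-methylene ketone under buffered, non-basic conditions, which should prevent isomerisation of the exocyclic alkene and so preserve C4; both side-chain epimers converge on 32.

## Compound list

1 | 2,3-dimethylbuta-1,3-diene | CC(=C)C(C)=C | starting material
2 | (E)-1,4-dibromo-2,3-dimethylbut-2-ene | BrC/C(C)=C(\C)CBr | intermediate
3 | (E)-2,3-dimethylbut-2-ene-1,4-diyl diacetate (not isolated) | CC(=O)OC/C(C)=C(\C)COC(C)=O | intermediate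
4 | (E)-2,3-dimethylbut-2-ene-1,4-diol | OC/C(C)=C(\C)CO | intermediate
5 | (E)-4-[(4-methoxybenzyl)oxy]-2,3-dimethylbut-2-en-1-ol | OC/C(C)=C(\C)COCc1ccc(OC)cc1 | intermediate
6 | (E)-4-[(4-methoxybenzyl)oxy]-2,3-dimethylbut-2-enal | O=C/C(C)=C(\C)COCc1ccc(OC)cc1 | intermediate
7 | (S)-but-3-yn-2-ol | C[C@H](O)C#C | starting material
8 | (S)-but-3-yn-2-yl methanesulfonate | C[C@H](OS(C)(=O)=O)C#C | intermediate
9 | (aR)-buta-1,2-dien-1-yl(ethyl)zinc (not isolated; the axial descriptor cannot be written in this SMILES) | CC[Zn]C=C=CC | intermediate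
10 | (3R,4R,5E)-7-[(4-methoxybenzyl)oxy]-3,5,6-trimethylhept-5-en-1-yn-4-ol (3,4-anti) | C#C[C@@H](C)[C@@H](O)/C(C)=C(\C)COCc1ccc(OC)cc1 | intermediate
11 | tert-butyl{[(3R,4R,5E)-7-[(4-methoxybenzyl)oxy]-3,5,6-trimethylhept-5-en-1-yn-4-yl]oxy}dimethylsilane | C#C[C@@H](C)[C@@H](O[Si](C)(C)C(C)(C)C)/C(C)=C(\C)COCc1ccc(OC)cc1 | intermediate
12 | tert-butyl{[(1S,2R,5S,6S)-6-{[(4-methoxybenzyl)oxy]methyl}-1,3,6-trimethylbicyclo[3.1.0]hex-3-en-2-yl]oxy}dimethylsilane (silyloxy anti to the cyclopropane, C6 methyl endo) | C1=C(C)[C@@H](O[Si](C)(C)C(C)(C)C)[C@@]2(C)[C@@H]1[C@]2(C)COCc1ccc(OC)cc1 | intermediate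
13 | (1S,2R,5S,6S)-6-{[(4-methoxybenzyl)oxy]methyl}-1,3,6-trimethylbicyclo[3.1.0]hex-3-en-2-ol | C1=C(C)[C@@H](O)[C@@]2(C)[C@@H]1[C@]2(C)COCc1ccc(OC)cc1 | intermediate
14 | (1S,2R,5S,6S)-6-{[(4-methoxybenzyl)oxy]methyl}-1,3,6-trimethylbicyclo[3.1.0]hex-3-en-2-yl N-phenylcarbamate | C1=C(C)[C@@H](OC(=O)Nc3ccccc3)[C@@]2(C)[C@@H]1[C@]2(C)COCc1ccc(OC)cc1 | intermediate
15 | pent-1-yn-3-ol (racemic) | CCC(O)C#C | starting material
16 | tert-butyldimethyl(pent-1-yn-3-yloxy)silane (racemic) | CCC(O[Si](C)(C)C(C)(C)C)C#C | intermediate
17 | (Z)-9-{2-bromo-3-[(tert-butyldimethylsilyl)oxy]pent-1-en-1-yl}-9-borabicyclo[3.3.1]nonane (not isolated) | CCC(O[Si](C)(C)C(C)(C)C)/C(Br)=C/B1C2CCCC1CCC2 | intermediate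
18 | [(2-bromopent-1-en-3-yl)oxy](tert-butyl)dimethylsilane (racemic) | CCC(O[Si](C)(C)C(C)(C)C)C(Br)=C | intermediate
19 | {3-[(tert-butyldimethylsilyl)oxy]pent-1-en-2-yl}lithium (not isolated) | [Li]C(=C)C(CC)O[Si](C)(C)C(C)(C)C | intermediate
20 | {3-[(tert-butyldimethylsilyl)oxy]pent-1-en-2-yl}magnesium bromide (not isolated) | Br[Mg]C(=C)C(CC)O[Si](C)(C)C(C)(C)C | intermediate
21 | N-lithio derivative of carbamate 14 (not isolated) | C1=C(C)[C@@H](OC(=O)N([Li])c3ccccc3)[C@@]2(C)[C@@H]1[C@]2(C)COCc1ccc(OC)cc1 | intermediate
22 | tert-butyl{[2-((1S,4R,5R,6S)-6-{[(4-methoxybenzyl)oxy]methyl}-1,3,6-trimethylbicyclo[3.1.0]hex-2-en-4-yl)pent-1-en-3-yl]oxy}dimethylsilane (side chain anti to the cyclopropane; both configurations at the side-chain carbinol carbon) | C=C(C(CC)O[Si](C)(C)C(C)(C)C)[C@H]1C(C)=C[C@@]2(C)[C@@H]1[C@]2(C)COCc1ccc(OC)cc1 | intermediate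
23 | [(1S,4R,5R,6S)-4-{3-[(tert-butyldimethylsilyl)oxy]pent-1-en-2-yl}-1,3,6-trimethylbicyclo[3.1.0]hex-2-en-6-yl]methanol | C=C(C(CC)O[Si](C)(C)C(C)(C)C)[C@H]1C(C)=C[C@@]2(C)[C@@H]1[C@]2(C)CO | intermediate
24 | (1S,4R,5R,6S)-4-{3-[(tert-butyldimethylsilyl)oxy]pent-1-en-2-yl}-1,3,6-trimethylbicyclo[3.1.0]hex-2-ene-6-carbaldehyde | C=C(C(CC)O[Si](C)(C)C(C)(C)C)[C@H]1C(C)=C[C@@]2(C)[C@@H]1[C@]2(C)C=O | intermediate
25 | methyl 2-methyl-3-oxopentanoate | CCC(=O)C(C)C(=O)OC | starting material
26 | lithium sodium dienolate (dianion) of 25 (not isolated) | CC=C([O-])C(C)=C([O-])OC.[Li+].[Na+] | intermediate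
27 | methyl 5-[(1S,4R,5R,6S)-4-{3-[(tert-butyldimethylsilyl)oxy]pent-1-en-2-yl}-1,3,6-trimethylbicyclo[3.1.0]hex-2-en-6-yl]-5-hydroxy-2,4-dimethyl-3-oxopentanoate (mixture at the three chain stereocentres) | C=C(C(CC)O[Si](C)(C)C(C)(C)C)[C@H]1C(C)=C[C@@]2(C)[C@@H]1[C@]2(C)C(O)C(C)C(=O)C(C)C(=O)OC | intermediate
28 | methyl 5-[(1S,4R,5R,6S)-4-{3-[(tert-butyldimethylsilyl)oxy]pent-1-en-2-yl}-1,3,6-trimethylbicyclo[3.1.0]hex-2-en-6-yl]-2,4-dimethyl-3,5-dioxopentanoate (keto and enol forms) | C=C(C(CC)O[Si](C)(C)C(C)(C)C)[C@H]1C(C)=C[C@@]2(C)[C@@H]1[C@]2(C)C(=O)C(C)C(=O)C(C)C(=O)OC | intermediate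
29 | 6-[(1S,4R,5R,6S)-4-{3-[(tert-butyldimethylsilyl)oxy]pent-1-en-2-yl}-1,3,6-trimethylbicyclo[3.1.0]hex-2-en-6-yl]-4-hydroxy-3,5-dimethyl-2H-pyran-2-one | C=C(C(CC)O[Si](C)(C)C(C)(C)C)[C@H]1C(C)=C[C@@]2(C)[C@@H]1[C@]2(C)c1oc(=O)c(C)c(O)c1C | intermediate
30 | 6-[(1S,4R,5R,6S)-4-{3-[(tert-butyldimethylsilyl)oxy]pent-1-en-2-yl}-1,3,6-trimethylbicyclo[3.1.0]hex-2-en-6-yl]-2-methoxy-3,5-dimethyl-4H-pyran-4-one | C=C(C(CC)O[Si](C)(C)C(C)(C)C)[C@H]1C(C)=C[C@@]2(C)[C@@H]1[C@]2(C)c1oc(OC)c(C)c(=O)c1C | intermediate
31 | 6-[(1S,4R,5R,6S)-4-(3-hydroxypent-1-en-2-yl)-1,3,6-trimethylbicyclo[3.1.0]hex-2-en-6-yl]-2-methoxy-3,5-dimethyl-4H-pyran-4-one | C=C(C(O)CC)[C@H]1C(C)=C[C@@]2(C)[C@@H]1[C@]2(C)c1oc(OC)c(C)c(=O)c1C | intermediate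
32 | 2-methoxy-3,5-dimethyl-6-[(1S,4R,5R,6S)-1,3,6-trimethyl-4-(3-oxopent-1-en-2-yl)bicyclo[3.1.0]hex-2-en-6-yl]-4H-pyran-4-one | C=C(C(=O)CC)[C@H]1C(C)=C[C@@]2(C)[C@@H]1[C@]2(C)c1oc(OC)c(C)c(=O)c1C | target

## Step count and risk

Total step count: 21. Longest linear sequence: 18 steps (steps 1–4, 6–10 and 13–21).

**Step 8 (key step).** The cyclopropyl gold carbene may be diverted into six-membered-ring or skeletal-rearrangement pathways, because both alkene carbons are fully substituted. The Lewis-acidic catalyst may ionise the allylic cyclopropylcarbinyl silyl ether of the product or cleave the benzylic ether. Facial selectivity may erode if the allylic-strain preference is weaker than expected. The fallback makes the same two bonds, C1–C5 and C5–C6, by intramolecular cyclopropanation of a diazo ketone. It sets out from aldehyde 6 and returns at 12. Aldehyde 6 is taken by the aldol sequence described under step 6 (through F1 and F2) to the silylated anti-aldol imide F3. Hydrolysis with LiOH/H2O2 gives (2S,3R,4E)-3-(TBSO)-6-(PMBO)-2,4,5-trimethylhex-4-enoic acid F6. Activation as a mixed anhydride and treatment with diazomethane give the diazo ketone (3S,4R,5E)-1-diazo-4-(TBSO)-7-(PMBO)-3,5,6-trimethylhept-5-en-2-one F7. Rh2(OAc)4 in CH2Cl2 closes both rings and gives the bicyclic ketone 2-(TBSO)-6-(PMBOCH2)-1,3,6-trimethylbicyclo[3.1.0]hexan-4-one F8, with the same allylic-strain control of the alkene face. KHMDS and PhNTf2 give the C3=C4 enol triflate F9; the cyclopropane bridgehead cannot enolise. Reduction with Pd(OAc)2, PPh3, Bu3N and HCO2H gives 12.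

**Step 13.** The carbamate may ionise before the copper complex transfers the vinyl group, which would scramble the regiochemistry and the facial selectivity. Transfer of an α-branched alkenyl group may be slow, so that protonation of the organometallic competes. The fallback replaces substitution by conjugate addition. It sets out from alcohol 13 and returns at 22. Oxidation of 13 with MnO2 gives the enone (1S,5S,6S)-6-(PMBOCH2)-1,3,6-trimethylbicyclo[3.1.0]hex-3-en-2-one F10. The cuprate made from 19 and CuI adds to C4 on the face away from the cyclopropane and its endo methyl, and the enolate is trapped with PhNTf2 as the enol triflate (1S,4S,5S,6S)-4-[3-(TBSO)pent-1-en-2-yl]-6-(PMBOCH2)-1,3,6-trimethylbicyclo[3.1.0]hex-2-en-2-yl trifluoromethanesulfonate F11. Reduction with Pd(OAc)2, PPh3, Bu3N and HCO2H gives 22.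

**Step 6.** Anti selectivity may be incomplete with the hindered tetrasubstituted enal, and the allenylzinc reagent may racemise if the mixture warms; both lower the enantiomeric purity that the key step can deliver. The fallback builds the same two centres by an auxiliary-controlled anti-aldol reaction. It sets out from aldehyde 6 and returns at 11. Commercial (R)-4-benzyl-3-propanoyl-1,3-oxazolidin-2-one (CCC(=O)N1[C@H](Cc2ccccc2)COC1=O) reacts with 6 under MgCl2, Et3N and Me3SiCl in EtOAc and gives the O-trimethylsilyl anti-aldol imide F1. The sense is assumed to follow the chelated enolate model, with attack opposite the benzyl group. Acidic methanol gives the free anti-aldol imide F2, and TBSOTf with 2,6-lutidine gives its silyl ether F3. LiBH4 gives the alcohol (2R,3R,4E)-3-(TBSO)-6-(PMBO)-2,4,5-trimethylhex-4-en-1-ol F4. Dess–Martin oxidation gives the aldehyde (2S,3R,4E)-3-(TBSO)-6-(PMBO)-2,4,5-trimethylhex-4-enal F5. Dimethyl (1-diazo-2-oxopropyl)phosphonate with K2CO3 in MeOH gives 11. Epimerisation at the α-carbon of F5 would be harmless, because that centre is erased in step 8.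

**Step 19.** Methylation may occur at the 4-hydroxyl and give the 4-methoxy-2-pyrone, and the triflic acid set free may remove the silyl ether or open the vinylcyclopropane. The fallback avoids the hydroxypyrone altogether. It sets out from diketo ester 28 and returns at 30. Dehydrative cyclisation of 28 with PPh3 and CCl4 closes the ring through the δ-ketone enol onto the ester carbonyl with loss of water, so that the ester methoxy group is kept and 30 forms directly without acid; no new compound is made (F0).

## Further compounds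

F1 | step 6 | (R)-4-benzyl-3-[(2S,3R,4E)-6-[(4-methoxybenzyl)oxy]-2,4,5-trimethyl-3-(trimethylsilyloxy)hex-4-enoyl]-1,3-oxazolidin-2-one | O=C(N1[C@H](Cc2ccccc2)COC1=O)[C@@H](C)[C@@H](O[Si](C)(C)C)/C(C)=C(\C)COCc1ccc(OC)cc1
F2 | step 6 | (R)-4-benzyl-3-[(2S,3R,4E)-3-hydroxy-6-[(4-methoxybenzyl)oxy]-2,4,5-trimethylhex-4-enoyl]-1,3-oxazolidin-2-one | O=C(N1[C@H](Cc2ccccc2)COC1=O)[C@@H](C)[C@@H](O)/C(C)=C(\C)COCc1ccc(OC)cc1
F3 | step 6 | (R)-4-benzyl-3-[(2S,3R,4E)-3-[(tert-butyldimethylsilyl)oxy]-6-[(4-methoxybenzyl)oxy]-2,4,5-trimethylhex-4-enoyl]-1,3-oxazolidin-2-one | O=C(N1[C@H](Cc2ccccc2)COC1=O)[C@@H](C)[C@@H](O[Si](C)(C)C(C)(C)C)/C(C)=C(\C)COCc1ccc(OC)cc1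
F4 | step 6 | (2R,3R,4E)-3-[(tert-butyldimethylsilyl)oxy]-6-[(4-methoxybenzyl)oxy]-2,4,5-trimethylhex-4-en-1-ol | OC[C@@H](C)[C@@H](O[Si](C)(C)C(C)(C)C)/C(C)=C(\C)COCc1ccc(OC)cc1
F5 | step 6 | (2S,3R,4E)-3-[(tert-butyldimethylsilyl)oxy]-6-[(4-methoxybenzyl)oxy]-2,4,5-trimethylhex-4-enal | O=C[C@@H](C)[C@@H](O[Si](C)(C)C(C)(C)C)/C(C)=C(\C)COCc1ccc(OC)cc1
F6 | step 8 | (2S,3R,4E)-3-[(tert-butyldimethylsilyl)oxy]-6-[(4-methoxybenzyl)oxy]-2,4,5-trimethylhex-4-enoic acid | OC(=O)[C@@H](C)[C@@H](O[Si](C)(C)C(C)(C)C)/C(C)=C(\C)COCc1ccc(OC)cc1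
F7 | step 8 | (3S,4R,5E)-4-[(tert-butyldimethylsilyl)oxy]-1-diazo-7-[(4-methoxybenzyl)oxy]-3,5,6-trimethylhept-5-en-2-one | [N-]=[N+]=CC(=O)[C@@H](C)[C@@H](O[Si](C)(C)C(C)(C)C)/C(C)=C(\C)COCc1ccc(OC)cc1
F8 | step 8 | 2-[(tert-butyldimethylsilyl)oxy]-6-{[(4-methoxybenzyl)oxy]methyl}-1,3,6-trimethylbicyclo[3.1.0]hexan-4-one (numbered and configured as 12; C3 methyl cis to the silyloxy group) | O=C1[C@@H](C)[C@@H](O[Si](C)(C)C(C)(C)C)[C@@]2(C)[C@@H]1[C@]2(C)COCc1ccc(OC)cc1
F9 | step 8 | 2-[(tert-butyldimethylsilyl)oxy]-6-{[(4-methoxybenzyl)oxy]methyl}-1,3,6-trimethylbicyclo[3.1.0]hex-3-en-4-yl trifluoromethanesulfonate (numbered and configured as 12) | FC(F)(F)S(=O)(=O)OC1=C(C)[C@@H](O[Si](C)(C)C(C)(C)C)[C@@]2(C)[C@@H]1[C@]2(C)COCc1ccc(OC)cc1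
F10 | step 13 | (1S,5S,6S)-6-{[(4-methoxybenzyl)oxy]methyl}-1,3,6-trimethylbicyclo[3.1.0]hex-3-en-2-one | C1=C(C)C(=O)[C@@]2(C)[C@@H]1[C@]2(C)COCc1ccc(OC)cc1
F11 | step 13 | (1S,4S,5S,6S)-4-{3-[(tert-butyldimethylsilyl)oxy]pent-1-en-2-yl}-6-{[(4-methoxybenzyl)oxy]methyl}-1,3,6-trimethylbicyclo[3.1.0]hex-2-en-2-yl trifluoromethanesulfonate | C=C(C(CC)O[Si](C)(C)C(C)(C)C)[C@H]1C(C)=C(OS(=O)(=O)C(F)(F)F)[C@@]2(C)[C@@H]1[C@]2(C)COCc1ccc(OC)cc1
F0 | step 19 | none | none
A1 | alternative 1 | 1,3-dimethylcyclopenta-1,3-diene | CC1=CC(C)=CC1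
A2 | alternative 1 | chloro(methyl)ketene (2-chloroprop-1-en-1-one) | CC(Cl)=C=O
A3 | alternative 1 | 7-chloro-1,3,7-trimethylbicyclo[3.2.0]hept-2-en-6-one (racemic, both C7 epimers) | CC1=CC2(C)C(C1)C(=O)C2(C)Cl
A4 | alternative 1 | methyl 1,3,6-trimethylbicyclo[3.1.0]hex-2-ene-6-carboxylate (C6 methyl endo, ester exo) | C1C(C)=C[C@@]2(C)[C@@H]1[C@]2(C)C(=O)OC
A5 | alternative 2 | 7-[(tert-butyldimethylsilyloxy)methyl]-5-diazo-1,3,7-trimethylbicyclo[4.1.0]hept-2-en-4-one | [N-]=[N+]=C1C(=O)C(C)=C[C@@]2(C)[C@@H]1[C@]2(C)CO[Si](C)(C)C(C)(C)C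
A6 | alternative 2 | 6-(tert-butyldimethylsilyloxymethyl)-N-methoxy-N,1,3,6-tetramethylbicyclo[3.1.0]hex-2-ene-4-carboxamide (amide anti to the cyclopropane) | CON(C)C(=O)[C@H]1C(C)=C[C@@]2(C)[C@@H]1[C@]2(C)CO[Si](C)(C)C(C)(C)C
A7 | alternative 3 | methyl 4-methoxy-2,5-dimethylbenzoate | COC(=O)c1cc(C)c(OC)cc1C
A8 | alternative 3 | methyl 1,2,5-trimethyl-4-oxocyclohexa-2,5-diene-1-carboxylate (racemic) | COC(=O)C1(C)C=C(C)C(=O)C=C1C
A9 | alternative 3 | methyl 1,3,6-trimethyl-4-oxobicyclo[3.1.0]hex-2-ene-6-carboxylate (C6 methyl endo, ester exo) | O=C1C(C)=C[C@@]2(C)[C@@H]1[C@]2(C)C(=O)OC
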